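**Plan**
- Retrosynthesis: the first cut is the C14–C15 single bond, the sp2–sp2 bond between the C13=C14 and C15=C15' alkenes at the middle of the nonaene. This gives a C21 pentaenyl boronate (ε-ring half) and a C19 tetraenyl iodide (oxirane half). The later cuts are olefinations: C15=C15', C13'=C14' and C9'=C10' on the ε half, C11=C12 and C7=C8 on the oxirane half.
- Enabling feature: C14 and C15 are both alkenyl CH carbons, far from the ε-ring (C1'–C6') and from the oxirane (C5, C6, O) fused to the cyclohexane ring. A stereoretentive, acid-free palladium cross-coupling can therefore join the halves without touching the acid-labile allylic oxirane or the C6' centre.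
- Forward: the oxirane is the only ring made (Sharpless epoxidation of β-cyclogeraniol); both carbocycles are bought. Each chain grows outward from its ring by Horner–Wadsworth–Emmons (HWE) steps, and the halves are joined last.
- Stereochemistry: C5/C6 come from D-(−)-diethyl tartrate in the Sharpless step and C6' from (R)-α-ionone. The E-alkenes come from HWE reactions, syn-carboalumination (C13=C14) and a boron–Wittig reaction (C15=C15'), and the coupling conserves them.

Key step: step 18

Assumption: (R)-α-ionone is bought as the single enantiomer, and phosphonate 5 is used as the commercial E/Z mixture (drawn E), since its anion equilibrates.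

**Route**

Step 1
Reactants: 1 β-cyclocitral (2,6,6-trimethylcyclohex-1-ene-1-carbaldehyde)
Product: 2 β-cyclogeraniol ((2,6,6-trimethylcyclohex-1-en-1-yl)methanol)
Conditions: NaBH4, MeOH, 0 °C
Reagents that add atoms: none
Why: Borohydride 1,2-reduction of the hindered enal should give the primary allylic alcohol that directs the epoxidation, and no stereocentre is formed.

Step 2
Reactants: 2 β-cyclogeraniol
Product: 3 [(1R,6R)-2,2,6-trimethyl-7-oxabicyclo[4.1.0]heptan-1-yl]methanol
Conditions: Ti(OiPr)4 (0.2 equiv), D-(−)-diethyl tartrate (0.25 equiv), t-BuOOH (anhydrous, in decane), 4 Å MS, CH2Cl2, −20 °C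
Reagents that add atoms: tert-butyl hydroperoxide, CC(C)(C)OO
Why: Katsuki–Sharpless asymmetric epoxidation, in which the titanium tartrate complex bound to the allylic OH delivers oxygen to one face of the tetrasubstituted alkene; with D-(−)-diethyl tartrate this should be the face giving (1R,6R), and the necessarily cis-fused oxirane sets both quaternary centres at once.

Step 3
Reactants: 3 epoxy alcohol
Product: 4 (1S,6R)-2,2,6-trimethyl-7-oxabicyclo[4.1.0]heptane-1-carbaldehyde
Conditions: (n-Pr4N)RuO4 (5 mol %), N-methylmorpholine N-oxide, 4 Å MS, CH2Cl2, 23 °C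
Reagents that add atoms: none
Why: Ley–Griffith oxidation is neutral and anhydrous, so the acid-labile oxirane should survive, and the quaternary α-carbon cannot epimerise.

Step 4
Reactants: 4 epoxy aldehyde; 5 ethyl (2E)-4-(diethoxyphosphoryl)-3-methylbut-2-enoate
Product: 6 ethyl (2E,4E)-3-methyl-5-[(1S,6R)-2,2,6-trimethyl-7-oxabicyclo[4.1.0]heptan-1-yl]penta-2,4-dienoate
Conditions: LiN(SiMe3)2, DMPU, THF, −78 → 23 °C; chromatography on Et3N-deactivated silica
Reagents that add atoms: none
Why: Horner–Wadsworth–Emmons olefination with the vinylogous phosphonate anion should give the (4E) alkene and mainly the (2E) ester, a minor (2Z) isomer being removed by chromatography, while the oxirane is inert to the base.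

Step 5
Reactants: 6 epoxy dienoate
Product: 7 (2E,4E)-3-methyl-5-[(1S,6R)-2,2,6-trimethyl-7-oxabicyclo[4.1.0]heptan-1-yl]penta-2,4-dien-1-ol
Conditions: i-Bu2AlH (2.5 equiv), CH2Cl2, −78 °C; aqueous Rochelle salt
Reagents that add atoms: none
Why: Hydride reduction of the conjugated ester at −78 °C should be much faster than opening of the fully substituted oxirane and gives the allylic alcohol with the alkene geometry unchanged.

Step 6
Reactants: 7 epoxy dienol
Product: 8 (2E,4E)-3-methyl-5-[(1S,6R)-2,2,6-trimethyl-7-oxabicyclo[4.1.0]heptan-1-yl]penta-2,4-dienal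
Conditions: activated MnO2 (excess), Na2CO3, CH2Cl2, 23 °C
Reagents that add atoms: none
Why: Heterogeneous MnO2 oxidation is selective for allylic alcohols and, buffered with carbonate, should leave the oxirane and the E-geometry intact.

Step 7
Reactants: 9 prop-2-yn-1-ol
Product: 11 (2E)-3-iodo-2-methylprop-2-en-1-ol, via alkenylalane 10 (not isolated)
Conditions: AlMe3 (3 equiv), Cp2ZrCl2 (0.25 equiv), CH2Cl2, 0 → 23 °C; then I2, THF, −30 → 0 °C; aqueous K2CO3
Reagents that add atoms: trimethylaluminium, C[Al](C)C; iodine, II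
Why: Negishi zirconium-catalysed carboalumination adds methyl and aluminium syn across the alkyne with aluminium at the terminus, and iodinolysis with retention should give the E trisubstituted alkenyl iodide that becomes C13=C14.

Step 8
Reactants: 11 iodo alcohol
Product: 12 (1E)-3-bromo-1-iodo-2-methylprop-1-ene
Conditions: CBr4, PPh3, CH2Cl2, 0 °C
Reagents that add atoms: carbon tetrabromide, BrC(Br)(Br)Br
Why: Appel bromination of the primary allylic alcohol proceeds under neutral conditions without touching the alkenyl iodide or its geometry.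

Step 9
Reactants: 12 allylic bromide
Product: 13 diethyl [(2E)-3-iodo-2-methylprop-2-en-1-yl]phosphonate
Conditions: P(OEt)3 (neat), 110 °C
Reagents that add atoms: triethyl phosphite, CCOP(OCC)OCC
Why: Michaelis–Arbuzov reaction at the allylic bromide; the alkenyl iodide does not react with the phosphite without a metal catalyst.

Step 10
Reactants: 8 epoxy dienal; 13 iodoallyl phosphonate
Product: 14 (1S,6R)-1-[(1E,3E,5E,7E)-8-iodo-3,7-dimethylocta-1,3,5,7-tetraen-1-yl]-2,2,6-trimethyl-7-oxabicyclo[4.1.0]heptane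
Conditions: NaN(SiMe3)2, THF, −78 °C (13 first, then 8), → 0 °C; dim light; Et3N-deactivated silica
Reagents that add atoms: none
Why: Horner–Wadsworth–Emmons olefination of the enal with the allylic phosphonate anion should form the disubstituted C11=C12 alkene E-selectively, the C13=C14 iodide geometry being carried in unchanged from 13.

Step 11
Reactants: 15 (R)-α-ionone ((3E)-4-[(1R)-2,6,6-trimethylcyclohex-2-en-1-yl]but-3-en-2-one); 16 triethyl phosphonoacetate
Product: 17 ethyl (2E,4E)-3-methyl-5-[(1R)-2,6,6-trimethylcyclohex-2-en-1-yl]penta-2,4-dienoate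
Conditions: NaH (slightly less than 16), THF, 0 → 40 °C; chromatography
Reagents that add atoms: none
Why: Horner–Wadsworth–Emmons olefination of the methyl ketone should give mainly the (2E) ester (the minor 2Z isomer is separated), and the stabilised phosphonate anion is too weak a base to remove the doubly allylic ring C1–H, so the stereocentre is kept.

Step 12
Reactants: 17 ε-dienoate
Product: 18 (2E,4E)-3-methyl-5-[(1R)-2,6,6-trimethylcyclohex-2-en-1-yl]penta-2,4-dien-1-ol
Conditions: i-Bu2AlH (2.5 equiv), CH2Cl2, −78 °C; aqueous Rochelle salt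
Reagents that add atoms: none
Why: Standard hydride reduction of a conjugated ester to the allylic alcohol, with no effect on the alkenes or the ring stereocentre.

Step 13
Reactants: 18 ε-dienol
Product: 19 (2E,4E)-3-methyl-5-[(1R)-2,6,6-trimethylcyclohex-2-en-1-yl]penta-2,4-dienal
Conditions: activated MnO2 (excess), CH2Cl2, 23 °C
Reagents that add atoms: none
Why: Selective allylic oxidation by MnO2 under neutral conditions should give the dienal without isomerising the ring double bond into conjugation.

Step 14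
Reactants: 19 ε-dienal; 5 ethyl (2E)-4-(diethoxyphosphoryl)-3-methylbut-2-enoate
Product: 20 ethyl (2E,4E,6E,8E)-3,7-dimethyl-9-[(1R)-2,6,6-trimethylcyclohex-2-en-1-yl]nona-2,4,6,8-tetraenoate
Conditions: LiN(SiMe3)2, DMPU, THF, −78 → 0 °C; dim light
Reagents that add atoms: none
Why: Horner–Wadsworth–Emmons chain extension of the retinoid type should give the new (4E) alkene and mainly the (2E) ester, the minor (2Z) isomer being removed by chromatography.

Step 15
Reactants: 20 tetraenoate
Product: 21 (2E,4E,6E,8E)-3,7-dimethyl-9-[(1R)-2,6,6-trimethylcyclohex-2-en-1-yl]nona-2,4,6,8-tetraen-1-ol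
Conditions: i-Bu2AlH (2.5 equiv), CH2Cl2, −78 °C; aqueous Rochelle salt; dim light
Reagents that add atoms: none
Why: Hydride reduction of the conjugated ester to the allylic alcohol, as in step 12.

Step 16
Reactants: 21 tetraenol
Product: 22 (2E,4E,6E,8E)-3,7-dimethyl-9-[(1R)-2,6,6-trimethylcyclohex-2-en-1-yl]nona-2,4,6,8-tetraenal
Conditions: activated MnO2 (excess), CH2Cl2, 23 °C, dim light
Reagents that add atoms: none
Why: Selective MnO2 oxidation of the polyenyl allylic alcohol should give the tetraenal without over-oxidation or change of geometry.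

Step 17
Reactants: 22 tetraenal; 23 2,2'-methylenebis(4,4,5,5-tetramethyl-1,3,2-dioxaborolane)
Product: 24 2-[(1E,3E,5E,7E,9E)-4,8-dimethyl-10-[(1R)-2,6,6-trimethylcyclohex-2-en-1-yl]deca-1,3,5,7,9-pentaen-1-yl]-4,4,5,5-tetramethyl-1,3,2-dioxaborolane
Conditions: lithium 2,2,6,6-tetramethylpiperidide (from the amine and n-BuLi), THF, 0 °C, 23 added; then 22 at −78 → 23 °C; dim light
Reagents that add atoms: none
Why: Boron–Wittig reaction, in which the α,α-diboryl carbanion adds to the aldehyde and syn elimination of the B–O unit should give the (E)-alkenyl boronate, setting the C15=C15' alkene.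

Step 18
Reactants: 24 pentaenyl boronate; 14 tetraenyl iodide
Product: 25 (5R,6S,6'R)-5,6-epoxy-5,6-dihydro-β,ε-carotene (target)
Conditions: Pd(OAc)2 (5 mol %), SPhos (2-dicyclohexylphosphino-2',6'-dimethoxybiphenyl, 10 mol %), K3PO4 (3 equiv, aqueous), THF, degassed, 23–40 °C, argon, dark; neutral alumina, then crystallisation
Reagents that add atoms: none
Why: Zerovalent palladium carrying SPhos inserts into the C14–I bond of 14 with retention; phosphate or hydroxide then links palladium to the boron of 24, the C15 alkenyl group transfers with retention, and reductive elimination forms the C14–C15 bond. The closest known reaction type is the alkenyl–alkenyl Suzuki–Miyaura coupling used to assemble polyenes and carotenoids from a polyenyl boronate and a polyenyl iodide. No ring is closed and no stereocentre is formed; the 13E and 15E geometries set in steps 7 and 17 pass through unchanged, as do the C5/C6 and C6' centres. The step needs chemoselective insertion into C–I over ionisation of the allylic oxirane at C6–O, and the far faster reaction of the alkenyl iodide plus the fully substituted C6 should secure it. The basic phosphate medium contains no acid, so the 5,6-epoxide should not rearrange to the furanoid oxide and the doubly allylic C6'–H is not removed. Exclusion of light and oxygen at near-ambient temperature should suppress E/Z scrambling, protodeboronation and homocoupling.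

**Compound list**

1 | β-cyclocitral, 2,6,6-trimethylcyclohex-1-ene-1-carbaldehyde | CC1=C(C=O)C(C)(C)CCC1 | starting material
2 | β-cyclogeraniol, (2,6,6-trimethylcyclohex-1-en-1-yl)methanol | CC1=C(CO)C(C)(C)CCC1 | intermediate
3 | [(1R,6R)-2,2,6-trimethyl-7-oxabicyclo[4.1.0]heptan-1-yl]methanol | OC[C@@]12O[C@]1(C)CCCC2(C)C | intermediate
4 | (1S,6R)-2,2,6-trimethyl-7-oxabicyclo[4.1.0]heptane-1-carbaldehyde | O=C[C@@]12O[C@]1(C)CCCC2(C)C | intermediate
5 | ethyl (2E)-4-(diethoxyphosphoryl)-3-methylbut-2-enoate | CCOC(=O)/C=C(\C)CP(=O)(OCC)OCC | starting material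
6 | ethyl (2E,4E)-3-methyl-5-[(1S,6R)-2,2,6-trimethyl-7-oxabicyclo[4.1.0]heptan-1-yl]penta-2,4-dienoate | CCOC(=O)/C=C(C)/C=C/[C@@]12O[C@]1(C)CCCC2(C)C | intermediate
7 | (2E,4E)-3-methyl-5-[(1S,6R)-2,2,6-trimethyl-7-oxabicyclo[4.1.0]heptan-1-yl]penta-2,4-dien-1-ol | OC/C=C(C)/C=C/[C@@]12O[C@]1(C)CCCC2(C)C | intermediate
8 | (2E,4E)-3-methyl-5-[(1S,6R)-2,2,6-trimethyl-7-oxabicyclo[4.1.0]heptan-1-yl]penta-2,4-dienal | O=C/C=C(C)/C=C/[C@@]12O[C@]1(C)CCCC2(C)C | intermediate
9 | prop-2-yn-1-ol | C#CCO | starting material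
10 | dimethylaluminium (2E)-3-(dimethylalumanyl)-2-methylprop-2-en-1-olate (alkenylalane) | C[Al](C)/C=C(\C)CO[Al](C)C | intermediate
11 | (2E)-3-iodo-2-methylprop-2-en-1-ol | OC/C(C)=C/I | intermediate
12 | (1E)-3-bromo-1-iodo-2-methylprop-1-ene | BrC/C(C)=C/I | intermediate
13 | diethyl [(2E)-3-iodo-2-methylprop-2-en-1-yl]phosphonate | CCOP(=O)(OCC)C/C(C)=C/I | intermediate
14 | (1S,6R)-1-[(1E,3E,5E,7E)-8-iodo-3,7-dimethylocta-1,3,5,7-tetraen-1-yl]-2,2,6-trimethyl-7-oxabicyclo[4.1.0]heptane | I/C=C(C)/C=C/C=C(C)/C=C/[C@@]12O[C@]1(C)CCCC2(C)C | intermediate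
15 | (R)-α-ionone, (3E)-4-[(1R)-2,6,6-trimethylcyclohex-2-en-1-yl]but-3-en-2-one | CC1=CCCC(C)(C)[C@H]1/C=C/C(C)=O | starting material
16 | triethyl phosphonoacetate | CCOC(=O)CP(=O)(OCC)OCC | starting material
17 | ethyl (2E,4E)-3-methyl-5-[(1R)-2,6,6-trimethylcyclohex-2-en-1-yl]penta-2,4-dienoate | CC1=CCCC(C)(C)[C@H]1/C=C/C(C)=C/C(=O)OCC | intermediate
18 | (2E,4E)-3-methyl-5-[(1R)-2,6,6-trimethylcyclohex-2-en-1-yl]penta-2,4-dien-1-ol | CC1=CCCC(C)(C)[C@H]1/C=C/C(C)=C/CO | intermediate
19 | (2E,4E)-3-methyl-5-[(1R)-2,6,6-trimethylcyclohex-2-en-1-yl]penta-2,4-dienal | CC1=CCCC(C)(C)[C@H]1/C=C/C(C)=C/C=O | intermediate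
20 | ethyl (2E,4E,6E,8E)-3,7-dimethyl-9-[(1R)-2,6,6-trimethylcyclohex-2-en-1-yl]nona-2,4,6,8-tetraenoate | CC1=CCCC(C)(C)[C@H]1/C=C/C(C)=C/C=C/C(C)=C/C(=O)OCC | intermediate
21 | (2E,4E,6E,8E)-3,7-dimethyl-9-[(1R)-2,6,6-trimethylcyclohex-2-en-1-yl]nona-2,4,6,8-tetraen-1-ol | CC1=CCCC(C)(C)[C@H]1/C=C/C(C)=C/C=C/C(C)=C/CO | intermediate
22 | (2E,4E,6E,8E)-3,7-dimethyl-9-[(1R)-2,6,6-trimethylcyclohex-2-en-1-yl]nona-2,4,6,8-tetraenal | CC1=CCCC(C)(C)[C@H]1/C=C/C(C)=C/C=C/C(C)=C/C=O | intermediate
23 | 2,2'-methylenebis(4,4,5,5-tetramethyl-1,3,2-dioxaborolane) | CC1(C)OB(CB2OC(C)(C)C(C)(C)O2)OC1(C)C | starting material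
24 | 2-[(1E,3E,5E,7E,9E)-4,8-dimethyl-10-[(1R)-2,6,6-trimethylcyclohex-2-en-1-yl]deca-1,3,5,7,9-pentaen-1-yl]-4,4,5,5-tetramethyl-1,3,2-dioxaborolane | CC1=CCCC(C)(C)[C@H]1/C=C/C(C)=C/C=C/C(C)=C/C=C/B1OC(C)(C)C(C)(C)O1 | intermediate
25 | (5R,6S,6'R)-5,6-epoxy-5,6-dihydro-β,ε-carotene | CC1=CCCC(C)(C)[C@H]1/C=C/C(C)=C/C=C/C(C)=C/C=C/C=C(C)/C=C/C=C(C)/C=C/[C@@]12O[C@]1(C)CCCC2(C)C | target

**Count**

Total steps: 18. Longest linear sequence: 8 steps (steps 1–6, 10 and 18 from β-cyclocitral; equally steps 11–18 from (R)-α-ionone).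

**Steps most likely to fail**

Step 18. Transmetalation of the long alkenyl boronate may be slow, so protodeboronation could compete, and palladium could scramble E/Z geometry or ionise the allylic oxirane in the aqueous base. The fallback replaces the base-mediated boron coupling by a neutral tin coupling. It sets out from aldehyde 22: a Takai–Hodgson stannyl olefination (CrCl2, Bu3SnCHBr2, LiI, THF/DMF, 23 °C) should give tributyl[(1E,3E,5E,7E,9E)-4,8-dimethyl-10-[(1R)-2,6,6-trimethylcyclohex-2-en-1-yl]deca-1,3,5,7,9-pentaen-1-yl]stannane F1. A Stille coupling of this stannane with iodide 14 (Pd2(dba)3, AsPh3, NMP, 23 °C, dark) should then give the target, and the route is rejoined at 25.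

Step 17. The α,α-diboryl carbanion may deprotonate the polyenal at the C3 methyl group instead of adding, and the B–O elimination may not be fully E-selective. The fallback sets the same alkene by a syn hydrometalation of an alkyne. It sets out from aldehyde 22: Ohira–Bestmann homologation (dimethyl (1-diazo-2-oxopropyl)phosphonate, K2CO3, MeOH, 0 → 23 °C) should give (6R)-6-[(1E,3E,5E,7E)-3,7-dimethyldeca-1,3,5,7-tetraen-9-yn-1-yl]-1,5,5-trimethylcyclohex-1-ene F2. Hydroboration of this alkyne with pinacolborane and catalytic Cp2Zr(H)Cl (Et3N, CH2Cl2, 23 °C) should give the (E)-boronate, and the route is rejoined at 24.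

Step 10. The γ-iodoallyl phosphonate carbanion may lose iodide (carbenoid-type decomposition), and enolisation of aldehyde 8 may lower conversion and 11E selectivity. The fallback inverts the polarity of the olefination so that the carbanion carries no iodine. It sets out from alcohol 7 and iodo alcohol 11. Appel bromination of 7 (CBr4, PPh3, 2,6-lutidine, CH2Cl2, −20 °C) should give (1S,6R)-1-[(1E,3E)-5-bromo-3-methylpenta-1,3-dien-1-yl]-2,2,6-trimethyl-7-oxabicyclo[4.1.0]heptane F3. Treatment with PPh3 (EtOAc, 23 °C) should give [(2E,4E)-3-methyl-5-[(1S,6R)-2,2,6-trimethyl-7-oxabicyclo[4.1.0]heptan-1-yl]penta-2,4-dien-1-yl]triphenylphosphonium bromide F4. Separately, MnO2 oxidation of 11 (CH2Cl2, 23 °C) should give (2E)-3-iodo-2-methylprop-2-enal F5. A Wittig reaction of the ylide from F4 (NaOMe, CH2Cl2/MeOH, 0 °C) with F5 should give the tetraenyl iodide after removal of any 5Z isomer by chromatography, and the route is rejoined at 14.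

Further compounds
F1 | step 18 | tributyl[(1E,3E,5E,7E,9E)-4,8-dimethyl-10-[(1R)-2,6,6-trimethylcyclohex-2-en-1-yl]deca-1,3,5,7,9-pentaen-1-yl]stannane | CC1=CCCC(C)(C)[C@H]1/C=C/C(C)=C/C=C/C(C)=C/C=C/[Sn](CCCC)(CCCC)CCCC
F2 | step 17 | (6R)-6-[(1E,3E,5E,7E)-3,7-dimethyldeca-1,3,5,7-tetraen-9-yn-1-yl]-1,5,5-trimethylcyclohex-1-ene | CC1=CCCC(C)(C)[C@H]1/C=C/C(C)=C/C=C/C(C)=C/C#C
F3 | step 10 | (1S,6R)-1-[(1E,3E)-5-bromo-3-methylpenta-1,3-dien-1-yl]-2,2,6-trimethyl-7-oxabicyclo[4.1.0]heptane | BrC/C=C(C)/C=C/[C@@]12O[C@]1(C)CCCC2(C)C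
F4 | step 10 | [(2E,4E)-3-methyl-5-[(1S,6R)-2,2,6-trimethyl-7-oxabicyclo[4.1.0]heptan-1-yl]penta-2,4-dien-1-yl]triphenylphosphonium bromide | [Br-].c1ccccc1[P+](c1ccccc1)(c1ccccc1)C/C=C(C)/C=C/[C@@]12O[C@]1(C)CCCC2(C)C
F5 | step 10 | (2E)-3-iodo-2-methylprop-2-enal | O=C/C(C)=C/I
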